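**Strategy.** Ring B of the target contains a methyl-bearing olefinic carbon, C8, three bonds from the quaternary ring-fusion carbon C1 (C8=C9–C10–C1), and C1 also carries C2, the ring A carbonyl carbon. The plan therefore joins C2 to C8 through an ester oxygen in a seven-membered lactone and lets the derived silyl ketene acetal undergo a [3,3] shift. One operation then forms the C1–C10 bond, closes the cycloheptene, places the C8=C9 olefin and sets the quaternary centre by chirality transfer from C8. The precursor is an enantiopure 4,7-divinyl-3,7-dimethyl-5-silyloxyoxepan-2-one, reached by Baeyer–Villiger oxidation of a cyclohexanone; ring A follows by Wacker oxidation and aldol closure.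

Key step: step 10

Numbering used below (target): ring A = C1 (quaternary, CH3), C2 (C=O), C3 (CH2), C4 (C(OH)-isopropyl), C5 (CH); ring B = C5, C6 (CH–O–anisoyl), C7 (CH2), C8 (olefinic, CH3), C9 (=CH), C10 (CH2), C1.

Assumption: the (S,S)-amide of step 4 is taken to remove the α-proton that leads to 5, by analogy with the sense recalled for 4-substituted cyclohexanones; if the first run shows the opposite sense, the (R,R)-amide is used and nothing else changes.

Remark: centres that are erased later are either left open (the C2 carbinol in 22 and 24) or drawn as the expected epimer (the methyl-bearing α-carbon in 14 and 15); either epimer converges.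

**Step 1**
Reactants: 1 2,6-dimethylbenzene-1,4-diol
Product: 2 all-cis-2,6-dimethylcyclohexane-1,4-diol (meso)
Conditions: H2 (60 bar), 5% Rh/Al2O3, EtOH, 50 °C; recrystallisation
Reagents that add atoms: none
Why: Heterogeneous arene hydrogenation over rhodium adds all hydrogens to the adsorbed face with little C–O hydrogenolysis, so the all-cis meso diol should predominate and is purified by crystallisation.

**Step 2**
Reactants: 2 all-cis-2,6-dimethylcyclohexane-1,4-diol
Product: 3 all-cis-4-[(tert-butyldimethylsilyl)oxy]-2,6-dimethylcyclohexan-1-ol (meso)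
Conditions: TBSCl (1.05 equiv), imidazole, DMF, 0 °C
Reagents that add atoms: tert-butyldimethylsilyl chloride (TBSCl), CC(C)(C)[Si](C)(C)Cl
Why: Steric differentiation in a silylation: the hydroxyl remote from the methyl groups is equatorial and unhindered, whereas the other is axial between two methyl-bearing carbons, so monosilylation at the remote oxygen is expected.

**Step 3**
Reactants: 3 all-cis-4-[(tert-butyldimethylsilyl)oxy]-2,6-dimethylcyclohexan-1-ol
Product: 4 (2R,4r,6S)-4-[(tert-butyldimethylsilyl)oxy]-2,6-dimethylcyclohexan-1-one (all-cis and meso)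
Conditions: Dess–Martin periodinane, CH2Cl2, rt
Reagents that add atoms: none
Why: Dess–Martin oxidation converts the hindered axial carbinol into the ketone without epimerisation; the product, with both methyls and the silyloxy group equatorial, is also the thermodynamic isomer and is meso.

**Step 4**
Reactants: 4 (2R,4r,6S)-4-[(tert-butyldimethylsilyl)oxy]-2,6-dimethylcyclohexan-1-one
Product: 5 (3S,5R)-5-[(tert-butyldimethylsilyl)oxy]-1,3-dimethyl-2-[(trimethylsilyl)oxy]cyclohex-1-ene
Conditions: (S,S)-bis(1-phenylethyl)amine, n-BuLi, Me3SiCl (present from the start), THF, −100 → −78 °C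
Reagents that add atoms: trimethylsilyl chloride, C[Si](C)(C)Cl
Why: Enantiotopic-proton-selective deprotonation of the meso ketone by the C2-symmetric chiral lithium amide with in situ silylation removes one of the two axial α-hydrogens, which decides which α-carbon becomes quaternary C8 and thereby fixes the absolute configuration of the whole series; the other two centres are untouched.

**Step 5**
Reactants: 5 (3S,5R)-5-[(tert-butyldimethylsilyl)oxy]-1,3-dimethyl-2-[(trimethylsilyl)oxy]cyclohex-1-ene; 6 phenyl vinyl sulfoxide
Product: 8 (2R,4R,6S)-2-[2-(benzenesulfinyl)ethyl]-4-[(tert-butyldimethylsilyl)oxy]-2,6-dimethylcyclohexan-1-one (both sulfur epimers), via lithium enolate 7 (not isolated)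
Conditions: MeLi (1.05 equiv), THF, 0 °C; then 6 (1.0 equiv), −78 → −20 °C; H2O
Reagents that add atoms: phenyl vinyl sulfoxide, C=CS(=O)c1ccccc1
Why: Methyllithium cleaves the trimethylsilyl enol ether to the amine-free, regiodefined lithium enolate 7, whose Michael addition to the vinyl sulfoxide (a vinyl cation equivalent) takes the stereoelectronically preferred axial path on the face opposite the equatorial methyl and silyloxy groups, so the new quaternary centre (future C8) carries the two-carbon chain trans to the silyloxy group.

**Step 6**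
Reactants: 8 (2R,4R,6S)-2-[2-(benzenesulfinyl)ethyl]-4-[(tert-butyldimethylsilyl)oxy]-2,6-dimethylcyclohexan-1-one
Product: 9 (2R,4R,6S)-4-[(tert-butyldimethylsilyl)oxy]-2-ethenyl-2,6-dimethylcyclohexan-1-one
Conditions: toluene, NaHCO3 (solid), 110 °C
Reagents that add atoms: none
Why: Thermal syn-elimination of the sulfoxide can only abstract a hydrogen from the CH2 attached to the quaternary carbon, so the vinyl group is the sole olefin formed and no stereocentre is touched.

**Step 7**
Reactants: 9 (2R,4R,6S)-4-[(tert-butyldimethylsilyl)oxy]-2-ethenyl-2,6-dimethylcyclohexan-1-one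
Product: 11 (4S,6R)-4-[(tert-butyldimethylsilyl)oxy]-6-ethenyl-2,6-dimethylcyclohex-2-en-1-one, via trimethylsilyl enol ether 10 (not isolated)
Conditions: LiN(iPr)2, Me3SiCl, THF, −78 → 0 °C; then Pd(OAc)2 (1.05 equiv), MeCN, rt
Reagents that add atoms: none
Why: Ito–Saegusa oxidation: only one α-hydrogen remains, so enolisation and silylation give a single silyl enol ether, and divalent palladium then forms the oxa-π-allyl complex and eliminates a ring β-hydride to the conjugated endocyclic enone; the α-methyl centre is erased on purpose and the quaternary and carbinol centres are untouched.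

**Step 8**
Reactants: 11 (4S,6R)-4-[(tert-butyldimethylsilyl)oxy]-6-ethenyl-2,6-dimethylcyclohex-2-en-1-one; 12 vinylmagnesium bromide
Product: 14 (2R,4S,5S,6S)-4-[(tert-butyldimethylsilyl)oxy]-2,5-diethenyl-2,6-dimethylcyclohexan-1-one, via trimethylsilyl enol ether 13 (not isolated)
Conditions: 12 (2 equiv), CuBr·SMe2 (10 mol%), Me3SiCl, THF, −78 °C; then 1 M HCl, THF, 0 °C
Reagents that add atoms: vinylmagnesium bromide, C=C[Mg]Br
Why: Copper-catalysed conjugate addition of the vinyl Grignard reagent, accelerated by Me3SiCl, enters anti to the adjacent γ-silyloxy group, which sets C5 with its vinyl trans to the silyloxy group and therefore cis to the vinyl on the quaternary carbon; acid hydrolysis of enol ether 13 gives the ketone, whose α-methyl configuration (equatorial expected) is of no consequence.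

**Step 9**
Reactants: 14 (2R,4S,5S,6S)-4-[(tert-butyldimethylsilyl)oxy]-2,5-diethenyl-2,6-dimethylcyclohexan-1-one
Product: 15 (3S,4S,5S,7R)-5-[(tert-butyldimethylsilyl)oxy]-4,7-diethenyl-3,7-dimethyloxepan-2-one
Conditions: mCPBA, NaHCO3, CH2Cl2, 0 °C → rt
Reagents that add atoms: 3-chloroperoxybenzoic acid (mCPBA), O=C(OO)c1cccc(Cl)c1
Why: Baeyer–Villiger oxidation: the fully substituted allylic α-carbon migrates in preference to the secondary one and with retention, which places the ring oxygen on C8 without change of configuration, while the buffered peracid oxidises the ketone faster than it epoxidises monosubstituted vinyl groups.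

**Step 10**
Reactants: 15 (3S,4S,5S,7R)-5-[(tert-butyldimethylsilyl)oxy]-4,7-diethenyl-3,7-dimethyloxepan-2-one
Product: 18 (1R,6S,7S)-6-[(tert-butyldimethylsilyl)oxy]-7-ethenyl-1,4-dimethylcyclohept-3-ene-1-carboxylic acid, via silyl ketene acetal 16 (not isolated), via silyl ester 17 (not isolated)
Conditions: LiN(iPr)2, TBSCl, THF–DMPU, −78 °C → rt; toluene, 100 °C; then THF–H2O, AcOH (cat.), rt
Reagents that add atoms: none
Why: Deprotonation at the only α-hydrogen and O-silylation give the cyclic silyl ketene acetal 16, in which C1=C2–O–C8–C9=C10 is a 1,5-diene held by the oxepane ring in a boat-like six-atom array, and a concerted suprafacial [3,3] shift (Ireland–Claisen rearrangement) then forms C1–C10 while O–C8 breaks. The closest known reaction type is the ester enolate Claisen rearrangement of alkenyl-substituted lactone silyl ketene acetals to cycloalkenecarboxylic acids. Ring B (C1, C5, C6, C7, C8, C9, C10) is closed by this sigmatropic transposition and not by a polar cyclisation, and the new olefin is forced to be C8=C9 and cis within the ring. The one new stereocentre, quaternary C1, is controlled by the C8 configuration: C10 can only reach the face of C1 on which the C8 vinyl group sits, and because that vinyl is cis to the C5 vinyl group (steps 5 and 8) the methyl ends cis and the carboxyl trans to the C5 vinyl group, which is the trans ring fusion of the target. The step needs face selectivity at C1 and a single enolisation site; the ring constraint secures the first, the lone α-hydrogen the second, and since the ring also fixes the ketene acetal geometry the configuration of the methyl-bearing α-carbon of 15 is irrelevant. Wet THF with a trace of acid then cleaves only the silyl ester.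

**Step 11**
Reactants: 18 (1R,6S,7S)-6-[(tert-butyldimethylsilyl)oxy]-7-ethenyl-1,4-dimethylcyclohept-3-ene-1-carboxylic acid
Product: 19 [(1R,6S,7S)-6-[(tert-butyldimethylsilyl)oxy]-7-ethenyl-1,4-dimethylcyclohept-3-en-1-yl]methanol
Conditions: LiAlH4, THF, 0 °C → rt
Reagents that add atoms: none
Why: Hydride reduction of the hindered α-quaternary carboxylic acid to the neopentyl-type primary alcohol; olefins, silyl ether and all stereocentres are inert to LiAlH4.

**Step 12**
Reactants: 19 [(1R,6S,7S)-6-[(tert-butyldimethylsilyl)oxy]-7-ethenyl-1,4-dimethylcyclohept-3-en-1-yl]methanol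
Product: 20 (1R,6S,7S)-6-[(tert-butyldimethylsilyl)oxy]-7-ethenyl-1,4-dimethylcyclohept-3-ene-1-carbaldehyde
Conditions: Dess–Martin periodinane, pyridine, CH2Cl2, rt
Reagents that add atoms: none
Why: Dess–Martin oxidation gives the C2 aldehyde, which can neither enolise nor epimerise because C1 is quaternary.

**Step 13**
Reactants: 20 (1R,6S,7S)-6-[(tert-butyldimethylsilyl)oxy]-7-ethenyl-1,4-dimethylcyclohept-3-ene-1-carbaldehyde
Product: 21 (1R,6S,7S)-7-acetyl-6-[(tert-butyldimethylsilyl)oxy]-1,4-dimethylcyclohept-3-ene-1-carbaldehyde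
Conditions: PdCl2 (10 mol%), CuCl (1 equiv), O2 (1 atm), DMF–H2O 7:1, rt
Reagents that add atoms: water, O
Why: Wacker–Tsuji oxidation: divalent palladium activates only the monosubstituted vinyl group (the trisubstituted ring olefin is inert) and water attacks its internal carbon, giving the methyl ketone that supplies C4 and C3; the mildly acidic medium leaves C5 and the silyl ether untouched.

**Step 14**
Reactants: 21 (1R,6S,7S)-7-acetyl-6-[(tert-butyldimethylsilyl)oxy]-1,4-dimethylcyclohept-3-ene-1-carbaldehyde
Product: 22 trans-fused bicyclic β-hydroxy ketone [target numbering: C2–OH as either epimer; C4=O; C6–OTBS; C8=C9; (1R,5S,6S)]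
Conditions: LiN(iPr)2 (1.05 equiv), THF, −78 °C; AcOH, −78 °C
Reagents that add atoms: none
Why: Intramolecular aldol addition: kinetic deprotonation takes the methyl group (C3) and not the hindered C5 methine, and the enolate closes ring A onto the neighbouring non-enolisable aldehyde in a 5-(enolexo)-exo-trig mode, the trans ring fusion being fixed beforehand by C1 and C5; the new C2 carbinol centre is not controlled and is removed in step 16, and the cold acid quench forestalls retro-aldol reaction, epimerisation at C5 and loss of the β-silyloxy group.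

**Step 15**
Reactants: 22 trans-fused bicyclic β-hydroxy ketone; 23 isopropylmagnesium chloride
Product: 24 bicyclic diol [target numbering: C2–OH as either epimer; C4 tertiary alcohol bearing isopropyl; C6–OTBS; (1R,4R,5S,6S)]
Conditions: 23 (4 equiv), anhydrous CeCl3 (4 equiv), THF, −78 → −40 °C; H2O
Reagents that add atoms: isopropylmagnesium chloride, CC(C)[Mg]Cl
Why: 1,2-Addition of the weakly basic organocerium reagent (one equivalent is spent on the C2 hydroxyl) to the C4 ketone from the face of the C5 hydrogen, because the axial angular methyl on C1 screens the opposite face of the trans-fused cyclopentanone; this sets C4 with isopropyl cis to the C5 hydrogen and hydroxyl cis to the angular methyl, as in the target.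

**Step 16**
Reactants: 24 bicyclic diol
Product: 25 bicyclic hydroxy ketone [target numbering: C2=O; C4–OH; C6–OTBS; (1R,4R,5S,6S)]
Conditions: Dess–Martin periodinane, pyridine, CH2Cl2, 0 °C → rt
Reagents that add atoms: none
Why: Dess–Martin oxidation acts only on the secondary C2 carbinol (both epimers converge), the tertiary C4 alcohol and the silyl ether being inert, and the buffered conditions spare the β-hydroxy ketone that results.

**Step 17**
Reactants: 25 bicyclic hydroxy ketone
Product: 26 keto diol [target numbering: C2=O; C4–OH; C6–OH; (1R,4R,5S,6S)]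
Conditions: HF·pyridine, pyridine, THF, 0 °C → rt
Reagents that add atoms: none
Why: Fluoride-mediated cleavage of the secondary silyl ether under buffered, non-basic conditions, chosen so that the tertiary β-hydroxy ketone suffers neither retro-aldol cleavage nor dehydration; no stereocentre is affected.

**Step 18**
Reactants: 26 keto diol; 27 4-methoxybenzoyl chloride
Product: 28 (3R,3aS,4S,8aR)-3-hydroxy-6,8a-dimethyl-1-oxo-3-(propan-2-yl)-1,2,3,3a,4,5,8,8a-octahydroazulen-4-yl 4-methoxybenzoate (CNP0232277.1)
Conditions: 27 (1.3 equiv), pyridine, DMAP (cat.), CH2Cl2, 0 °C → rt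
Reagents that add atoms: 4-methoxybenzoyl chloride, COc1ccc(C(=O)Cl)cc1
Why: Acylation under nucleophilic catalysis of the only reactive hydroxyl, the secondary one at C6, with retention at C6; the tertiary C4 hydroxyl is too hindered to be esterified under these mild conditions.

**Compound list**

1 | 2,6-dimethylbenzene-1,4-diol | Cc1cc(O)cc(C)c1O | starting material
2 | all-cis-2,6-dimethylcyclohexane-1,4-diol (meso) | C[C@@H]1C[C@H](O)C[C@H](C)[C@@H]1O | intermediate
3 | all-cis-4-[(tert-butyldimethylsilyl)oxy]-2,6-dimethylcyclohexan-1-ol (meso) | C[C@@H]1C[C@H](O[Si](C)(C)C(C)(C)C)C[C@H](C)[C@@H]1O | intermediate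
4 | (2R,4r,6S)-4-[(tert-butyldimethylsilyl)oxy]-2,6-dimethylcyclohexan-1-one (meso) | C[C@@H]1C[C@H](O[Si](C)(C)C(C)(C)C)C[C@H](C)C1=O | intermediate
5 | (3S,5R)-5-[(tert-butyldimethylsilyl)oxy]-1,3-dimethyl-2-[(trimethylsilyl)oxy]cyclohex-1-ene | CC1=C(O[Si](C)(C)C)[C@@H](C)C[C@@H](O[Si](C)(C)C(C)(C)C)C1 | intermediate
6 | phenyl vinyl sulfoxide | C=CS(=O)c1ccccc1 | starting material
7 | lithium enolate corresponding to 5 | CC1=C([O-])[C@@H](C)C[C@@H](O[Si](C)(C)C(C)(C)C)C1.[Li+] | intermediate
8 | (2R,4R,6S)-2-[2-(benzenesulfinyl)ethyl]-4-[(tert-butyldimethylsilyl)oxy]-2,6-dimethylcyclohexan-1-one (sulfur epimers) | O=S(CC[C@@]1(C)C[C@H](O[Si](C)(C)C(C)(C)C)C[C@H](C)C1=O)c1ccccc1 | intermediate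
9 | (2R,4R,6S)-4-[(tert-butyldimethylsilyl)oxy]-2-ethenyl-2,6-dimethylcyclohexan-1-one | C=C[C@@]1(C)C[C@H](O[Si](C)(C)C(C)(C)C)C[C@H](C)C1=O | intermediate
10 | trimethylsilyl enol ether of 9 | C=C[C@@]1(C)C[C@H](O[Si](C)(C)C(C)(C)C)CC(C)=C1O[Si](C)(C)C | intermediate
11 | (4S,6R)-4-[(tert-butyldimethylsilyl)oxy]-6-ethenyl-2,6-dimethylcyclohex-2-en-1-one | C=C[C@@]1(C)C[C@H](O[Si](C)(C)C(C)(C)C)C=C(C)C1=O | intermediate
12 | vinylmagnesium bromide | C=C[Mg]Br | starting material
13 | trimethylsilyl enol ether of 14 | C=C[C@@]1(C)C[C@H](O[Si](C)(C)C(C)(C)C)[C@@H](C=C)C(C)=C1O[Si](C)(C)C | intermediate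
14 | (2R,4S,5S,6S)-4-[(tert-butyldimethylsilyl)oxy]-2,5-diethenyl-2,6-dimethylcyclohexan-1-one | C=C[C@@]1(C)C[C@H](O[Si](C)(C)C(C)(C)C)[C@@H](C=C)[C@H](C)C1=O | intermediate
15 | (3S,4S,5S,7R)-5-[(tert-butyldimethylsilyl)oxy]-4,7-diethenyl-3,7-dimethyloxepan-2-one | C=C[C@@]1(C)C[C@H](O[Si](C)(C)C(C)(C)C)[C@@H](C=C)[C@H](C)C(=O)O1 | intermediate
16 | tert-butyldimethylsilyl ketene acetal of 15 | C=C[C@@]1(C)C[C@H](O[Si](C)(C)C(C)(C)C)[C@@H](C=C)C(C)=C(O[Si](C)(C)C(C)(C)C)O1 | intermediate
17 | tert-butyldimethylsilyl ester of 18 | CC1=CC[C@@](C)(C(=O)O[Si](C)(C)C(C)(C)C)[C@H](C=C)[C@@H](O[Si](C)(C)C(C)(C)C)C1 | intermediate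
18 | (1R,6S,7S)-6-[(tert-butyldimethylsilyl)oxy]-7-ethenyl-1,4-dimethylcyclohept-3-ene-1-carboxylic acid | CC1=CC[C@@](C)(C(=O)O)[C@H](C=C)[C@@H](O[Si](C)(C)C(C)(C)C)C1 | intermediate
19 | [(1R,6S,7S)-6-[(tert-butyldimethylsilyl)oxy]-7-ethenyl-1,4-dimethylcyclohept-3-en-1-yl]methanol | CC1=CC[C@@](C)(CO)[C@H](C=C)[C@@H](O[Si](C)(C)C(C)(C)C)C1 | intermediate
20 | (1R,6S,7S)-6-[(tert-butyldimethylsilyl)oxy]-7-ethenyl-1,4-dimethylcyclohept-3-ene-1-carbaldehyde | CC1=CC[C@@](C)(C=O)[C@H](C=C)[C@@H](O[Si](C)(C)C(C)(C)C)C1 | intermediate
21 | (1R,6S,7S)-7-acetyl-6-[(tert-butyldimethylsilyl)oxy]-1,4-dimethylcyclohept-3-ene-1-carbaldehyde | CC1=CC[C@@](C)(C=O)[C@H](C(C)=O)[C@@H](O[Si](C)(C)C(C)(C)C)C1 | intermediate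
22 | trans-fused bicyclic β-hydroxy ketone, (1R,5S,6S) in target numbering, C2 carbinol as either epimer | CC1=CC[C@@]2(C)C(O)CC(=O)[C@@H]2[C@@H](O[Si](C)(C)C(C)(C)C)C1 | intermediate
23 | isopropylmagnesium chloride | CC(C)[Mg]Cl | starting material
24 | bicyclic diol, (1R,4R,5S,6S) in target numbering, C2 carbinol as either epimer | CC1=CC[C@@]2(C)C(O)C[C@@](O)(C(C)C)[C@@H]2[C@@H](O[Si](C)(C)C(C)(C)C)C1 | intermediate
25 | bicyclic hydroxy ketone, (1R,4R,5S,6S) in target numbering | CC1=CC[C@@]2(C)C(=O)C[C@@](O)(C(C)C)[C@@H]2[C@@H](O[Si](C)(C)C(C)(C)C)C1 | intermediate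
26 | keto diol, (1R,4R,5S,6S) in target numbering | CC1=CC[C@@]2(C)C(=O)C[C@@](O)(C(C)C)[C@@H]2[C@@H](O)C1 | intermediate
27 | 4-methoxybenzoyl chloride | COc1ccc(C(=O)Cl)cc1 | starting material
28 | (3R,3aS,4S,8aR)-3-hydroxy-6,8a-dimethyl-1-oxo-3-(propan-2-yl)-1,2,3,3a,4,5,8,8a-octahydroazulen-4-yl 4-methoxybenzoate | COc1ccc(C(=O)O[C@H]2CC(C)=CC[C@@]3(C)C(=O)C[C@@](O)(C(C)C)[C@H]23)cc1 | target

**Step count and risk**

Total: 18 steps. Longest linear sequence: 18 steps (1 → 28); compounds 6, 12, 23 and 27 enter as purchased reagents.

Step 10 is the pivot of the route, but its reaction class is established for 7-alkenyl oxepan-2-ones and its stereochemical outcome is fixed by the ring. The three steps judged most likely to fail are those that depend on substrate-specific selectivity.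

(a) Step 4. What may go wrong: the chiral amide may discriminate the two enantiotopic axial α-hydrogens of this 2,6-dimethyl-4-silyloxy ketone insufficiently, or in the opposite sense. The fallback replaces asymmetric deprotonation by resolution through a chiral Michael acceptor. It sets out from 4: LiN(iPr)2 in THF at −78 °C gives the racemic enolate, that is 7 together with its mirror image, lithium enolate of opposite configuration F1. The mixture is added to enantiopure (R)-4-methylphenyl vinyl sulfoxide (C=C[S@@](=O)c1ccc(C)cc1, purchased). This gives two diastereomers, (R)-sulfinyl adduct with the ring configuration of 8 F2 and (R)-sulfinyl adduct with the mirror-image ring F3, which are separated by chromatography or crystallisation. Heating F2 alone in toluene over NaHCO3 brings the route back at 9, enantiopure, at the cost of half the material.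

(b) Step 5. What may go wrong: conjugate addition of the hindered tetrasubstituted enolate may be slow, and proton transfer from the product to the α-sulfinyl carbanion may lead to polyaddition or to erosion of face selectivity. The fallback replaces the anionic C–C bond formation by a cationic one and sets out from 5, used directly as the nucleophile. 1-Chloroethyl phenyl sulfide F4, made from ethyl phenyl sulfide and N-chlorosuccinimide, is ionised by ZnBr2 (cat.) in CH2Cl2. The thionium ion is captured by the silyl enol ether on the same axial face to give α-[1-(phenylsulfanyl)ethyl] ketone F5. NaIO4 in MeOH–H2O gives sulfoxide F6, whose thermal syn-elimination can take only a methyl hydrogen, so the route is rejoined at 9.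

(c) Step 15. What may go wrong: β-hydride transfer from the secondary organometallic and enolisation toward C5 (with loss of the C6 silyloxy group) may outrun addition, and the aldolate may cleave by retro-aldol reaction. The fallback uses an sp2 nucleophile followed by chemoselective hydrogenation and sets out from 22. Isopropenylmagnesium bromide with CeCl3, which cannot deliver hydride and is sterically smaller, adds to C4 from the same face to give isopropenyl diol F7. Hydrogenation with RhCl(PPh3)3 in benzene saturates the 1,1-disubstituted olefin and leaves the trisubstituted ring olefin, and the route is rejoined at 24.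

**Further compounds**

F1 | step 4 | lithium enolate of opposite configuration (mirror image of 7) | CC1=C([O-])[C@H](C)C[C@H](O[Si](C)(C)C(C)(C)C)C1.[Li+]
F2 | step 4 | (2R,4R,6S)-4-[(tert-butyldimethylsilyl)oxy]-2,6-dimethyl-2-{2-[(R)-4-methylbenzenesulfinyl]ethyl}cyclohexan-1-one | Cc1ccc(cc1)[S@](=O)CC[C@@]1(C)C[C@H](O[Si](C)(C)C(C)(C)C)C[C@H](C)C1=O
F3 | step 4 | (2S,4S,6R)-4-[(tert-butyldimethylsilyl)oxy]-2,6-dimethyl-2-{2-[(R)-4-methylbenzenesulfinyl]ethyl}cyclohexan-1-one | Cc1ccc(cc1)[S@](=O)CC[C@]1(C)C[C@@H](O[Si](C)(C)C(C)(C)C)C[C@@H](C)C1=O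
F4 | step 5 | 1-chloroethyl phenyl sulfide | CC(Cl)Sc1ccccc1
F5 | step 5 | 4-[(tert-butyldimethylsilyl)oxy]-2,6-dimethyl-2-[1-(phenylsulfanyl)ethyl]cyclohexan-1-one with the ring configuration of 9 (side-chain carbon unassigned) | CC(Sc1ccccc1)[C@@]1(C)C[C@H](O[Si](C)(C)C(C)(C)C)C[C@H](C)C1=O
F6 | step 5 | 2-[1-(benzenesulfinyl)ethyl]-4-[(tert-butyldimethylsilyl)oxy]-2,6-dimethylcyclohexan-1-one with the ring configuration of 9 | CC(S(=O)c1ccccc1)[C@@]1(C)C[C@H](O[Si](C)(C)C(C)(C)C)C[C@H](C)C1=O
F7 | step 15 | isopropenyl analogue of diol 24 | CC1=CC[C@@]2(C)C(O)C[C@@](O)(C(C)=C)[C@@H]2[C@@H](O[Si](C)(C)C(C)(C)C)C1
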